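**Plan**
1. Cuts: six O-benzyl groups; the C4–styryl bond of ring A (Suzuki–Miyaura) and a helper oxygen at C5 (removed as its triflate); O1–C2 and C3a–C3 of the ring-A dihydrofuran together, as a formal [3+2] union of 4-hydroxystilbene 15 with 2-benzyloxy-6-bromo-1,4-benzoquinone 18; the stilbene bond of 15 (Heck); C2'–C3' of the ring-B dihydrofuran (carbene C–H insertion).
2. Enabling feature: C2 carries a 4-hydroxyphenyl ring, so the C2=C3 alkene of 15 is a vinylogous enol. C3 (the carbon on ring B) is nucleophilic and C2 becomes a para-quinone methide carbon. Ring A (O1 on C7a, O on C6, carbon on C4) is a para-quinone once an extra oxygen sits on C5, which makes C3a electrophilic and turns a quinone oxygen into O1.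
3. Forward order: ring-B dihydrofuran, then the stilbene, then the ring-A dihydrofuran on the quinone (both halves joined), then styryl at C4, removal of the C5 oxygen, debenzylation.
4. Stereochemistry: C3' from the chiral dirhodium carboxylate in the C–H insertion and C2' by acid epimerisation to trans; C3 from the chiral phosphoric acid in the [3+2] step and C2 trans from the ring closure; both alkenes E from the Heck reaction and from syn-hydroboration/Suzuki coupling.

Key step: step 12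

Remark: locants O1, C2, C3, C3a, C4–C7, C7a belong to the dihydrobenzofuran that carries the styryl group (benzo ring = ring A) and primed locants to the second one (benzo ring = ring B). "Group G" means (2R,3R)-7-(benzyloxy)-2-[4-(benzyloxy)phenyl]-3-[3,5-bis(benzyloxy)phenyl]-2,3-dihydro-1-benzofuran-5-yl. The dirhodium catalyst antipodes written are assumed to give the drawn configurations; the sense of induction would be checked in the first run and the antipode used if needed. For the phosphoric acid in step 12 the sense is not assigned in advance and would also be checked in the first run.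

Step 1
Reactants: 1 3-(benzyloxy)-2-hydroxybenzaldehyde
Product: 2 3-(benzyloxy)-5-bromo-2-hydroxybenzaldehyde
Conditions: NBS, MeCN, 0 °C to rt
Reagents that add atoms: N-bromosuccinimide, O=C1CCC(=O)N1Br
Why: Electrophilic aromatic bromination; the free OH directs to its para position C5, the ortho position being blocked by the benzyloxy group.

Step 2
Reactants: 2 3-(benzyloxy)-5-bromo-2-hydroxybenzaldehyde; 3 4-(benzyloxy)benzyl chloride
Product: 4 3-(benzyloxy)-2-{[4-(benzyloxy)benzyl]oxy}-5-bromobenzaldehyde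
Conditions: K2CO3, DMF, 60 °C
Reagents that add atoms: none
Why: Williamson ether synthesis; the benzylic CH2 introduced here becomes C2' of the ring-B dihydrofuran.

Step 3
Reactants: 4 3-(benzyloxy)-2-{[4-(benzyloxy)benzyl]oxy}-5-bromobenzaldehyde; 5 1,3-bis(benzyloxy)-5-bromobenzene
Product: 7 [3,5-bis(benzyloxy)phenyl](3-(benzyloxy)-2-{[4-(benzyloxy)benzyl]oxy}-5-bromophenyl)methanol (racemic), via aryl Grignard reagent 6 (not isolated)
Conditions: 5, Mg turnings, THF, reflux; then 4, THF, 0 °C; aq NH4Cl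
Reagents that add atoms: none
Why: Grignard addition to the aldehyde; the aryl bromide of 4 should not exchange at 0 °C, and the racemic carbinol centre is erased in step 4.

Step 4
Reactants: 7 the diarylmethanol
Product: 8 [3,5-bis(benzyloxy)phenyl](3-(benzyloxy)-2-{[4-(benzyloxy)benzyl]oxy}-5-bromophenyl)methanone
Conditions: activated MnO2, CH2Cl2, rt
Reagents that add atoms: none
Why: MnO2 oxidation of a doubly benzylic alcohol to the benzophenone; benzyl ethers and the aryl bromide are inert.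

Step 5
Reactants: 8 the diaryl ketone
Product: 9 hydrazone of 8
Conditions: N2H4·H2O (excess), AcOH (cat.), EtOH, 85 °C
Reagents that add atoms: hydrazine hydrate, NN.O
Why: Condensation of the hindered diaryl ketone with hydrazine gives the free hydrazone needed as diazo precursor.

Step 6
Reactants: 9 the hydrazone
Product: 11 (2S,3R)-7-(benzyloxy)-2-[4-(benzyloxy)phenyl]-3-[3,5-bis(benzyloxy)phenyl]-5-bromo-2,3-dihydro-1-benzofuran (cis), via diaryldiazomethane 10 (not isolated)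
Conditions: MnO2, CH2Cl2, 0 °C, filtration; filtrate added to Rh2(R-PTAD)4 (dirhodium tetrakis[(R)-(1-adamantyl)(N-phthalimido)acetate], 1 mol %), CH2Cl2, 0 °C
Reagents that add atoms: none
Why: Dehydrogenation to the diazo compound followed by dirhodium-catalysed intramolecular 1,5 C–H insertion of the donor/donor carbene into the ether CH2; the chiral carboxylate ligands set C3' (R) and the concerted insertion should give the cis isomer, while no other benzylic C–H can reach the carbene.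

Step 7
Reactants: 11 the cis-dihydrobenzofuran
Product: 12 (2R,3R)-7-(benzyloxy)-2-[4-(benzyloxy)phenyl]-3-[3,5-bis(benzyloxy)phenyl]-5-bromo-2,3-dihydro-1-benzofuran (trans)
Conditions: TFA (5 equiv), CH2Cl2 (dilute), 0 °C to rt
Reagents that add atoms: none
Why: Acid-mediated epimerisation; reversible heterolysis of O1'–C2' to the 4-alkoxybenzylic cation and reclosure should give the thermodynamically favoured trans isomer, C3' being untouched.

Step 8
Reactants: 12 the trans bromide; 13 4-acetoxystyrene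
Product: 14 4-[(E)-2-(group G)ethenyl]phenyl acetate
Conditions: Pd(OAc)2 (5 mol %), P(o-tol)3, Et3N, DMF, 100 °C
Reagents that add atoms: none
Why: Heck reaction; syn insertion and syn beta-hydride elimination give the E stilbene.

Step 9
Reactants: 14 the stilbene acetate
Product: 15 4-[(E)-2-(group G)ethenyl]phenol
Conditions: K2CO3 (0.2 equiv), MeOH/THF, 0 °C to rt, argon
Reagents that add atoms: none
Why: Mild transesterification frees the single phenol that activates the alkene in step 12; benzyl ethers are stable.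

Step 10
Reactants: 16 2-(benzyloxy)phenol
Product: 17 2-(benzyloxy)-6-bromophenol
Conditions: NBS, i-Pr2NH (10 mol %), CH2Cl2, 0 °C
Reagents that add atoms: N-bromosuccinimide, O=C1CCC(=O)N1Br
Why: Amine-catalysed ortho-selective bromination of a phenol; the N-bromoamine delivers bromine next to the hydrogen-bonded OH.

Step 11
Reactants: 17 2-(benzyloxy)-6-bromophenol
Product: 18 2-(benzyloxy)-6-bromo-1,4-benzoquinone
Conditions: (KSO3)2NO (potassium nitrosodisulfonate, 2.2 equiv), KH2PO4, H2O/acetone, 0 °C to rt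
Reagents that add atoms: potassium nitrosodisulfonate, [K+].[K+].[O]N(S(=O)(=O)[O-])S(=O)(=O)[O-]
Why: Teuber oxidation of a phenol with a free para position to the para-quinone.

Step 12
Reactants: 15 4-[(E)-2-(group G)ethenyl]phenol; 18 2-(benzyloxy)-6-bromo-1,4-benzoquinone
Product: 20 (2S,3S)-6-(benzyloxy)-4-bromo-3-(group G)-2-(4-hydroxyphenyl)-2,3-dihydro-1-benzofuran-5-ol, via quinone methide hydroquinone 19 (not isolated)
Conditions: TRIP [3,3'-bis(2,4,6-triisopropylphenyl)-1,1'-binaphthyl-2,2'-diyl hydrogen phosphate, 10 mol %; the enantiomer that gives the (2S,3S) product], 4 Å MS, toluene/CH2Cl2, −20 °C, argon, dark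
Reagents that add atoms: none
Why: Proposed new method: the phosphoric acid should bind the C1 carbonyl of 18 through P–OH and the phenolic OH of 15 through P=O, so that the vinylogous enol carbon of the 4-hydroxystilbene (the alkene carbon on ring B, future C3) adds in Michael fashion to the unsubstituted C5 of the quinone (future C3a) and tautomerisation gives the hydroquinone para-quinone methide 19. The hydroquinone oxygen ortho to the new C–C bond then closes the dihydrofuran by 5-exo-trig oxa-1,6-addition to the quinone methide carbon (future C2). The closest known reaction types are the TiCl4-promoted formal [3+2] cycloaddition of 2-alkoxy-1,4-benzoquinones with (E)-propenylarenes and the chiral phosphoric acid-catalysed [3+2] couplings of quinones and quinone monoimides with enecarbamates and hydroxystyrenes; a 4-hydroxystilbene with a 2-alkoxy-6-bromoquinone has not been used. C3 is set in the Michael step by the catalyst (the stereocentres of the ring-B dihydrofuran are remote and should not interfere), and C2 follows from C3 because the reversible ring closure places the two aryl groups trans. Regioselectivity on the alkene is secured by the single free phenol, the only oxygen that can form a quinone methide (all others are benzyl ethers). Regioselectivity on the quinone is secured by the benzyloxy group, which makes C3 of the quinone an electron-rich enol ether carbon and leaves C5 as the only acceptor site, and only the C4 oxygen is ortho to the new bond.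

Step 13
Reactants: 21 1-(benzyloxy)-4-ethynylbenzene
Product: 22 2-{(E)-2-[4-(benzyloxy)phenyl]ethenyl}-4,4,5,5-tetramethyl-1,3,2-dioxaborolane
Conditions: pinacolborane, Cp2Zr(H)Cl (10 mol %), Et3N (10 mol %), neat, 60 °C
Reagents that add atoms: pinacolborane, [H]B1OC(C)(C)C(C)(C)O1
Why: Zirconium-catalysed syn hydroboration of a terminal alkyne gives the (E)-alkenylboronate.

Step 14
Reactants: 20 the bromo hydroquinone monoether; 22 the (E)-alkenylboronate
Product: 23 (2S,3S)-6-(benzyloxy)-4-{(E)-2-[4-(benzyloxy)phenyl]ethenyl}-3-(group G)-2-(4-hydroxyphenyl)-2,3-dihydro-1-benzofuran-5-ol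
Conditions: Pd(OAc)2 (5 mol %), SPhos (2-dicyclohexylphosphino-2',6'-dimethoxybiphenyl, 10 mol %), K3PO4, dioxane/H2O, 80 °C, degassed
Reagents that add atoms: none
Why: Suzuki–Miyaura coupling with retention of alkene geometry; the bulky electron-rich biarylphosphine should allow oxidative addition at the di-ortho-substituted bromide and the phenols are tolerated as phenoxides.

Step 15
Reactants: 23 the diphenol
Product: 24 allyl 4-[(2S,3S)-6-(benzyloxy)-4-{(E)-2-[4-(benzyloxy)phenyl]ethenyl}-3-(group G)-5-hydroxy-2,3-dihydro-1-benzofuran-2-yl]phenyl carbonate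
Conditions: allyl chloroformate (1.05 equiv), pyridine, CH2Cl2, −40 to 0 °C
Reagents that add atoms: allyl chloroformate, C=CCOC(=O)Cl
Why: Acylation under steric control; the unhindered 4-hydroxyphenyl OH should react while the C5 OH, flanked by the styryl and benzyloxy groups, stays free.

Step 16
Reactants: 24 the allyl carbonate
Product: 25 the C5 trifluoromethanesulfonate of 24
Conditions: Tf2O, pyridine, CH2Cl2, 0 °C
Reagents that add atoms: trifluoromethanesulfonic anhydride, O=S(=O)(OS(=O)(=O)C(F)(F)F)C(F)(F)F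
Why: Triflation of the remaining hindered phenol activates the helper oxygen at C5 for removal.

Step 17
Reactants: 25 the aryl triflate allyl carbonate
Product: 26 4-[(2S,3S)-6-(benzyloxy)-4-{(E)-2-[4-(benzyloxy)phenyl]ethenyl}-3-(group G)-2,3-dihydro-1-benzofuran-2-yl]phenol
Conditions: Pd(OAc)2 (10 mol %), dppf (1,1'-bis(diphenylphosphino)ferrocene), HCO2H, Et3N, DMF, 70 °C, degassed
Reagents that add atoms: none
Why: Palladium-catalysed formate reduction of the aryl triflate removes the C5 oxygen, and the same zerovalent palladium/formate system cleaves the allyl carbonate through its pi-allyl complex (released as propene), so helper oxygen and temporary protecting group leave in one operation.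

Step 18
Reactants: 26 the hexabenzyl ether
Product: 27 (2S,3S)-3-[(2R,3R)-3-(3,5-dihydroxyphenyl)-7-hydroxy-2-(4-hydroxyphenyl)-2,3-dihydro-1-benzofuran-5-yl]-2-(4-hydroxyphenyl)-4-[(E)-2-(4-hydroxyphenyl)ethenyl]-2,3-dihydro-1-benzofuran-6-ol (CNP0172909.1)
Conditions: BCl3 (1 M in CH2Cl2, excess), pentamethylbenzene, CH2Cl2, −78 to −40 °C; MeOH quench
Reagents that add atoms: none
Why: BCl3 cleavage of aryl benzyl ethers with pentamethylbenzene as non-basic cation scavenger; at low temperature the stilbene and the benzylic C–O bonds of both dihydrofurans should survive, and any reversible opening at C2 or C2' would reclose to the trans isomers.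

**Compound list**
1 | 3-(benzyloxy)-2-hydroxybenzaldehyde | O=Cc1cccc(OCc2ccccc2)c1O | starting material
2 | 3-(benzyloxy)-5-bromo-2-hydroxybenzaldehyde | O=Cc1cc(Br)cc(OCc2ccccc2)c1O | intermediate
3 | 4-(benzyloxy)benzyl chloride | ClCc1ccc(OCc2ccccc2)cc1 | starting material
4 | 3-(benzyloxy)-2-{[4-(benzyloxy)benzyl]oxy}-5-bromobenzaldehyde | O=Cc1cc(Br)cc(OCc2ccccc2)c1OCc1ccc(OCc2ccccc2)cc1 | intermediate
5 | 1,3-bis(benzyloxy)-5-bromobenzene | Brc1cc(OCc2ccccc2)cc(OCc2ccccc2)c1 | starting material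
6 | [3,5-bis(benzyloxy)phenyl]magnesium bromide | Br[Mg]c1cc(OCc2ccccc2)cc(OCc2ccccc2)c1 | intermediate (not isolated)
7 | [3,5-bis(benzyloxy)phenyl](3-(benzyloxy)-2-{[4-(benzyloxy)benzyl]oxy}-5-bromophenyl)methanol (racemic) | OC(c1cc(OCc2ccccc2)cc(OCc2ccccc2)c1)c1cc(Br)cc(OCc2ccccc2)c1OCc1ccc(OCc2ccccc2)cc1 | intermediate
8 | [3,5-bis(benzyloxy)phenyl](3-(benzyloxy)-2-{[4-(benzyloxy)benzyl]oxy}-5-bromophenyl)methanone | O=C(c1cc(OCc2ccccc2)cc(OCc2ccccc2)c1)c1cc(Br)cc(OCc2ccccc2)c1OCc1ccc(OCc2ccccc2)cc1 | intermediate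
9 | hydrazone of 8 | NN=C(c1cc(OCc2ccccc2)cc(OCc2ccccc2)c1)c1cc(Br)cc(OCc2ccccc2)c1OCc1ccc(OCc2ccccc2)cc1 | intermediate
10 | diaryldiazomethane from 9 | [N-]=[N+]=C(c1cc(OCc2ccccc2)cc(OCc2ccccc2)c1)c1cc(Br)cc(OCc2ccccc2)c1OCc1ccc(OCc2ccccc2)cc1 | intermediate (not isolated)
11 | (2S,3R)-7-(benzyloxy)-2-[4-(benzyloxy)phenyl]-3-[3,5-bis(benzyloxy)phenyl]-5-bromo-2,3-dihydro-1-benzofuran (cis) | Brc1cc(OCc2ccccc2)c2c(c1)[C@@H](c1cc(OCc3ccccc3)cc(OCc3ccccc3)c1)[C@@H](c1ccc(OCc3ccccc3)cc1)O2 | intermediate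
12 | (2R,3R)-7-(benzyloxy)-2-[4-(benzyloxy)phenyl]-3-[3,5-bis(benzyloxy)phenyl]-5-bromo-2,3-dihydro-1-benzofuran (trans) | Brc1cc(OCc2ccccc2)c2c(c1)[C@@H](c1cc(OCc3ccccc3)cc(OCc3ccccc3)c1)[C@H](c1ccc(OCc3ccccc3)cc1)O2 | intermediate
13 | 4-acetoxystyrene | CC(=O)Oc1ccc(C=C)cc1 | starting material
14 | 4-[(E)-2-(group G)ethenyl]phenyl acetate | CC(=O)Oc1ccc(/C=C/c2cc(OCc3ccccc3)c3c(c2)[C@@H](c2cc(OCc4ccccc4)cc(OCc4ccccc4)c2)[C@H](c2ccc(OCc4ccccc4)cc2)O3)cc1 | intermediate
15 | 4-[(E)-2-(group G)ethenyl]phenol | Oc1ccc(/C=C/c2cc(OCc3ccccc3)c3c(c2)[C@@H](c2cc(OCc4ccccc4)cc(OCc4ccccc4)c2)[C@H](c2ccc(OCc4ccccc4)cc2)O3)cc1 | intermediate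
16 | 2-(benzyloxy)phenol | Oc1ccccc1OCc1ccccc1 | starting material
17 | 2-(benzyloxy)-6-bromophenol | Oc1c(Br)cccc1OCc1ccccc1 | intermediate
18 | 2-(benzyloxy)-6-bromo-1,4-benzoquinone | O=C1C=C(Br)C(=O)C(OCc2ccccc2)=C1 | intermediate
19 | 4-[(S)-2-(4-(benzyloxy)-2-bromo-3,6-dihydroxyphenyl)-2-(group G)ethylidene]cyclohexa-2,5-dien-1-one | Oc1cc(OCc2ccccc2)c(O)c(Br)c1[C@H](c1cc(OCc2ccccc2)c2c(c1)[C@@H](c1cc(OCc3ccccc3)cc(OCc3ccccc3)c1)[C@H](c1ccc(OCc3ccccc3)cc1)O2)C=C1C=CC(=O)C=C1 | intermediate (not isolated)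
20 | (2S,3S)-6-(benzyloxy)-4-bromo-3-(group G)-2-(4-hydroxyphenyl)-2,3-dihydro-1-benzofuran-5-ol | Brc1c(O)c(OCc2ccccc2)cc2c1[C@H](c1cc(OCc3ccccc3)c3c(c1)[C@@H](c1cc(OCc4ccccc4)cc(OCc4ccccc4)c1)[C@H](c1ccc(OCc4ccccc4)cc1)O3)[C@@H](c1ccc(O)cc1)O2 | intermediate
21 | 1-(benzyloxy)-4-ethynylbenzene | C#Cc1ccc(OCc2ccccc2)cc1 | starting material
22 | 2-{(E)-2-[4-(benzyloxy)phenyl]ethenyl}-4,4,5,5-tetramethyl-1,3,2-dioxaborolane | CC1(C)OB(/C=C/c2ccc(OCc3ccccc3)cc2)OC1(C)C | intermediate
23 | (2S,3S)-6-(benzyloxy)-4-{(E)-2-[4-(benzyloxy)phenyl]ethenyl}-3-(group G)-2-(4-hydroxyphenyl)-2,3-dihydro-1-benzofuran-5-ol | c1ccccc1COc1ccc(/C=C/c2c(O)c(OCc3ccccc3)cc3c2[C@H](c2cc(OCc4ccccc4)c4c(c2)[C@@H](c2cc(OCc5ccccc5)cc(OCc5ccccc5)c2)[C@H](c2ccc(OCc5ccccc5)cc2)O4)[C@@H](c2ccc(O)cc2)O3)cc1 | intermediate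
24 | allyl carbonate of the 4-hydroxyphenyl OH of 23 | c1ccccc1COc1ccc(/C=C/c2c(O)c(OCc3ccccc3)cc3c2[C@H](c2cc(OCc4ccccc4)c4c(c2)[C@@H](c2cc(OCc5ccccc5)cc(OCc5ccccc5)c2)[C@H](c2ccc(OCc5ccccc5)cc2)O4)[C@@H](c2ccc(OC(=O)OCC=C)cc2)O3)cc1 | intermediate
25 | C5 trifluoromethanesulfonate of 24 | c1ccccc1COc1ccc(/C=C/c2c(OS(=O)(=O)C(F)(F)F)c(OCc3ccccc3)cc3c2[C@H](c2cc(OCc4ccccc4)c4c(c2)[C@@H](c2cc(OCc5ccccc5)cc(OCc5ccccc5)c2)[C@H](c2ccc(OCc5ccccc5)cc2)O4)[C@@H](c2ccc(OC(=O)OCC=C)cc2)O3)cc1 | intermediate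
26 | 4-[(2S,3S)-6-(benzyloxy)-4-{(E)-2-[4-(benzyloxy)phenyl]ethenyl}-3-(group G)-2,3-dihydro-1-benzofuran-2-yl]phenol | c1ccccc1COc1ccc(/C=C/c2cc(OCc3ccccc3)cc3c2[C@H](c2cc(OCc4ccccc4)c4c(c2)[C@@H](c2cc(OCc5ccccc5)cc(OCc5ccccc5)c2)[C@H](c2ccc(OCc5ccccc5)cc2)O4)[C@@H](c2ccc(O)cc2)O3)cc1 | intermediate
27 | (2S,3S)-3-[(2R,3R)-3-(3,5-dihydroxyphenyl)-7-hydroxy-2-(4-hydroxyphenyl)-2,3-dihydro-1-benzofuran-5-yl]-2-(4-hydroxyphenyl)-4-[(E)-2-(4-hydroxyphenyl)ethenyl]-2,3-dihydro-1-benzofuran-6-ol | Oc1ccc(/C=C/c2cc(O)cc3c2[C@H](c2cc(O)c4c(c2)[C@@H](c2cc(O)cc(O)c2)[C@H](c2ccc(O)cc2)O4)[C@@H](c2ccc(O)cc2)O3)cc1 | target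

**Totals**
Total step count: 18. Longest linear sequence: 15 (steps 1–9, 12, 14–18).

**Steps most likely to fail**

Step 12 (proposed method). What may go wrong: electron transfer from the phenol to the quinone followed by radical homocoupling, attack through the wrong alkene carbon, or poor facial selectivity. Fallback with known chemistry: the ring-A dihydrofuran is built by the same donor/donor carbene C–H insertion that is used for ring B, which makes C2–C3 instead of the two bonds of step 12. 5-Bromoresorcinol is formylated (POCl3, DMF; Vilsmeier–Haack) to 2-bromo-4,6-dihydroxybenzaldehyde F1, benzylated at the para OH (BnBr, NaHCO3, KI, MeCN) to 4-(benzyloxy)-2-bromo-6-hydroxybenzaldehyde F2 and alkylated with 3 (K2CO3, DMF) to 4-(benzyloxy)-2-{[4-(benzyloxy)benzyl]oxy}-6-bromobenzaldehyde F3. Bromide 12 is lithiated (n-BuLi, THF, −78 °C) and added to F3 to give the diarylmethanol F4, which is oxidised (MnO2) to the ketone F5 and condensed with N2H4·H2O to the hydrazone F6. MnO2 gives the diazo compound F7, and Rh2(S-PTAD)4 should cyclise it to the cis-dihydrobenzofuran F8. TFA epimerises C2 to the trans bromide F9, Suzuki–Miyaura coupling with 22 (Pd(OAc)2, SPhos, K3PO4) gives the heptabenzyl ether F10, and BCl3/pentamethylbenzene as in step 18 comes back to the route at 27.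

Step 14. What may go wrong: slow oxidative addition at the di-ortho-substituted, phenoxide-bearing bromide and competing protodeboronation of 22. Fallback: Stille coupling of 20 with tributyl(vinyl)stannane (Pd(PPh3)4, toluene, 100 °C) transfers the small vinyl group to give the 4-vinyl compound F11. A Heck reaction of F11 with 1-(benzyloxy)-4-iodobenzene (Pd(OAc)2, Et3N, DMF, 80 °C) then builds the stilbene at the unhindered alkene terminus and comes back to the route at 23.

Step 17. What may go wrong: sluggish reduction of the di-ortho-substituted triflate, 1,4-migration of palladium to the styryl group with loss of E geometry, or O-allylation of the liberated phenoxide. Fallback: the two tasks are separated and the hydride step is replaced by borylation and protodeboronation. Removal of the allyl carbonate from 25 (Pd(PPh3)4, morpholine, THF, rt) gives the phenol triflate F12. Miyaura borylation (B2pin2, PdCl2(dppf), KOAc, dioxane, 90 °C) gives the pinacol boronate F13, and protodeboronation (CsF, H2O, dioxane, 100 °C) comes back to the route at 26.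

**Further compounds**
F1 | step 12 | 2-bromo-4,6-dihydroxybenzaldehyde | O=Cc1c(O)cc(O)cc1Br
F2 | step 12 | 4-(benzyloxy)-2-bromo-6-hydroxybenzaldehyde | O=Cc1c(O)cc(OCc2ccccc2)cc1Br
F3 | step 12 | 4-(benzyloxy)-2-{[4-(benzyloxy)benzyl]oxy}-6-bromobenzaldehyde | O=Cc1c(OCc2ccc(OCc3ccccc3)cc2)cc(OCc2ccccc2)cc1Br
F4 | step 12 | (4-(benzyloxy)-2-{[4-(benzyloxy)benzyl]oxy}-6-bromophenyl)(group G)methanol (both carbinol epimers) | OC(c1c(OCc2ccc(OCc3ccccc3)cc2)cc(OCc2ccccc2)cc1Br)c1cc(OCc2ccccc2)c2c(c1)[C@@H](c1cc(OCc3ccccc3)cc(OCc3ccccc3)c1)[C@H](c1ccc(OCc3ccccc3)cc1)O2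
F5 | step 12 | (4-(benzyloxy)-2-{[4-(benzyloxy)benzyl]oxy}-6-bromophenyl)(group G)methanone | O=C(c1c(OCc2ccc(OCc3ccccc3)cc2)cc(OCc2ccccc2)cc1Br)c1cc(OCc2ccccc2)c2c(c1)[C@@H](c1cc(OCc3ccccc3)cc(OCc3ccccc3)c1)[C@H](c1ccc(OCc3ccccc3)cc1)O2
F6 | step 12 | hydrazone of F5 | NN=C(c1c(OCc2ccc(OCc3ccccc3)cc2)cc(OCc2ccccc2)cc1Br)c1cc(OCc2ccccc2)c2c(c1)[C@@H](c1cc(OCc3ccccc3)cc(OCc3ccccc3)c1)[C@H](c1ccc(OCc3ccccc3)cc1)O2
F7 | step 12 | diazo compound from F6 | [N-]=[N+]=C(c1c(OCc2ccc(OCc3ccccc3)cc2)cc(OCc2ccccc2)cc1Br)c1cc(OCc2ccccc2)c2c(c1)[C@@H](c1cc(OCc3ccccc3)cc(OCc3ccccc3)c1)[C@H](c1ccc(OCc3ccccc3)cc1)O2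
F8 | step 12 | (2R,3S)-6-(benzyloxy)-2-[4-(benzyloxy)phenyl]-4-bromo-3-(group G)-2,3-dihydro-1-benzofuran (cis) | Brc1cc(OCc2ccccc2)cc2c1[C@H](c1cc(OCc3ccccc3)c3c(c1)[C@@H](c1cc(OCc4ccccc4)cc(OCc4ccccc4)c1)[C@H](c1ccc(OCc4ccccc4)cc1)O3)[C@H](c1ccc(OCc3ccccc3)cc1)O2
F9 | step 12 | (2S,3S)-6-(benzyloxy)-2-[4-(benzyloxy)phenyl]-4-bromo-3-(group G)-2,3-dihydro-1-benzofuran (trans) | Brc1cc(OCc2ccccc2)cc2c1[C@H](c1cc(OCc3ccccc3)c3c(c1)[C@@H](c1cc(OCc4ccccc4)cc(OCc4ccccc4)c1)[C@H](c1ccc(OCc4ccccc4)cc1)O3)[C@@H](c1ccc(OCc3ccccc3)cc1)O2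
F10 | step 12 | heptabenzyl ether of 27 | c1ccccc1COc1ccc(/C=C/c2cc(OCc3ccccc3)cc3c2[C@H](c2cc(OCc4ccccc4)c4c(c2)[C@@H](c2cc(OCc5ccccc5)cc(OCc5ccccc5)c2)[C@H](c2ccc(OCc5ccccc5)cc2)O4)[C@@H](c2ccc(OCc4ccccc4)cc2)O3)cc1
F11 | step 14 | (2S,3S)-6-(benzyloxy)-4-ethenyl-3-(group G)-2-(4-hydroxyphenyl)-2,3-dihydro-1-benzofuran-5-ol | C=Cc1c(O)c(OCc2ccccc2)cc2c1[C@H](c1cc(OCc3ccccc3)c3c(c1)[C@@H](c1cc(OCc4ccccc4)cc(OCc4ccccc4)c1)[C@H](c1ccc(OCc4ccccc4)cc1)O3)[C@@H](c1ccc(O)cc1)O2
F12 | step 17 | C5 trifluoromethanesulfonate of 23 with free 4-hydroxyphenyl group | c1ccccc1COc1ccc(/C=C/c2c(OS(=O)(=O)C(F)(F)F)c(OCc3ccccc3)cc3c2[C@H](c2cc(OCc4ccccc4)c4c(c2)[C@@H](c2cc(OCc5ccccc5)cc(OCc5ccccc5)c2)[C@H](c2ccc(OCc5ccccc5)cc2)O4)[C@@H](c2ccc(O)cc2)O3)cc1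
F13 | step 17 | C5 pinacol boronate corresponding to F12 | c1ccccc1COc1ccc(/C=C/c2c(B3OC(C)(C)C(C)(C)O3)c(OCc3ccccc3)cc3c2[C@H](c2cc(OCc4ccccc4)c4c(c2)[C@@H](c2cc(OCc5ccccc5)cc(OCc5ccccc5)c2)[C@H](c2ccc(OCc5ccccc5)cc2)O4)[C@@H](c2ccc(O)cc2)O3)cc1
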